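**Plan**

1. Cuts: the C6–O ester bond (angelate last); C14=C15 and C12=C13 (two Wittig reactions); C9–C11 (Negishi coupling on a C9 enol triflate); and, in ring A, C1–C10 and C4–C5 (Diels–Alder).
2. Enabling feature: ring B (C5–C10) has methyl groups on C8 and C10 on both sides of C9 and an oxygen on C6 para to C9. This is the pattern of 2,6-dimethyl-1,4-benzoquinone with C9 and C6 as its carbonyl carbons, so ring B is bought and only ring A has to be closed.
3. Forward: quinone and 4-methylpenta-1,3-diene close ring A; C5 is epimerised; conjugate hydride at C7 gives the C9 enolate, whose triflate is coupled with a C11–C12 acetal unit; the C6 ketone is reduced, the ring A alkene hydrogenated, the 8-ene hydroborated; the C12 aldehyde is extended to the 12E,14-diene; angeloylation ends the route.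
4. Stereochemistry: C10 from the chiral oxazaborolidinium catalyst (the only absolute control); C5 by equilibration to the trans ring fusion; C6 (α, equatorial) by dissolving-metal reduction; C8 and C9 together by syn hydroboration on the face opposite the C10 methyl; 12E from a stabilised ylide; the Z ester alkene comes with angelic acid.

Key step: step 1

Numbering: labdane numbering is used for the decalin core and the side chain (ring A = C1–C5, C10; ring B = C5–C10; C11 onwards on C9); β is the face of the C10 methyl group.

Assumption: the α-C–H···O binding model for quinones is taken to assign the (8aS) adduct to the (R)-prolinol-derived catalyst; if the sense proves opposite, the (S)-catalyst is used and nothing else changes.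

**Step 1**
Reactants: 1 2,6-dimethyl-1,4-benzoquinone; 2 4-methylpenta-1,3-diene
Product: 3 cis-fused adduct (4aR,8aS)-2,5,5,8a-tetramethyl-4a,5,8,8a-tetrahydronaphthalene-1,4-dione (2,7-diene-6,9-dione; 10β-CH3; 5β-H)
Conditions: (R)-3,3-diphenyl-1-(2-methylphenyl)tetrahydro-1H,3H-pyrrolo[1,2-c][1,3,2]oxazaborole (20 mol %) + HNTf2 (18 mol %), 2 (3 equiv), CH2Cl2, −78 → −20 °C
Reagents that add atoms: none
Why: Proposed new method: the protonated oxazaborolidine binds the C6 carbonyl, the only one flanked by ring C–H bonds and so able to make the α-C–H···O contact to the catalyst oxygen, which makes the methyl-bearing C10 the electrophilic β-carbon; the unsubstituted diene terminus C1 attacks C10 and the tertiary allyl cation/boron enolate pair then closes C4–C5, so the [4+2] addition is strongly asynchronous or stepwise and does not need a well-populated s-cis conformer. The closest known reaction type is the oxazaborolidinium-catalysed enantioselective Diels–Alder reaction of methyl-substituted 1,4-benzoquinones with simple and silyloxy-substituted 1,3-dienes, which gives angular-methyl cis-decalins; a diene with a fully substituted terminus has not been shown in it. Ring A (C1–C5, C10) is closed by intermolecular [4+2] cycloaddition, suprafacial on the quinone double bond, in the stepwise limit by six-membered recombination of the C5 enolate carbon with the C4 end of the allyl cation. C10 is set by the catalyst, whose carbinol phenyl group covers one face of the bound C5=C10 double bond, and C5 follows from the suprafacial addition (cis to C1; it is corrected in step 2). The step needs C1-to-C10 regiochemistry, secured by the site of coordination and by the strain of joining the gem-dimethyl carbon to the methyl-bearing C10, and it needs one enantiotopic face, which rests on the catalyst; the adduct cannot aromatise because C10 is quaternary.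

**Step 2**
Reactants: 3 cis-fused adduct
Product: 4 trans-fused enedione (4aS,8aS)-2,5,5,8a-tetramethyl-4a,5,8,8a-tetrahydronaphthalene-1,4-dione (5α-H)
Conditions: DBU (0.2 equiv), toluene, rt
Reagents that add atoms: none
Why: base-mediated epimerisation α to the C6 ketone through the C5 enolate, which cannot end in aromatisation because C10 is quaternary, should settle C5 in the thermodynamically preferred trans ring fusion (H opposite the C10 methyl), as in the classical equilibration of angular-methyl quinone adducts.

**Step 3**
Reactants: 4 trans-fused enedione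
Product: 6 C9 enol triflate (4,4,8,10β-tetramethyl-6-oxo-5αH-decal-2,8-dien-9-yl trifluoromethanesulfonate), via lithium C9 enolate 5 (not isolated)
Conditions: LiBH(s-Bu)3 (1.1 equiv), THF, −78 °C; then PhNTf2 (1.3 equiv), −78 → 0 °C
Reagents that add atoms: N-phenylbis(trifluoromethanesulfonimide), O=S(=O)(N(c1ccccc1)S(=O)(=O)C(F)(F)F)C(F)(F)F
Why: reductive triflation, in which the bulky hydride adds in conjugate fashion to the unsubstituted enedione carbon C7 (β to the C9 carbonyl) and so gives the tetrasubstituted C8=C9 enolate regiospecifically with the C6 ketone untouched, and O-sulfonylation traps it; no stereocenter is formed.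

**Step 4**
Reactants: 6 C9 enol triflate; 7 (1,3-dioxolan-2-ylmethyl)zinc bromide
Product: 8 9-(1,3-dioxolan-2-ylmethyl)-4,4,8,10β-tetramethyl-5αH-decal-2,8-dien-6-one
Conditions: 7 (2.5 equiv, 0.5 M in THF), Pd(OAc)2 (5 mol %), SPhos (10 mol %), THF, 50 °C
Reagents that add atoms: none
Why: Negishi coupling, for which enol triflates of the 2,6,6-trisubstituted cyclohexenyl type are proven partners of zerovalent palladium and alkylzinc halides, the organozinc tolerating the C6 ketone; it forms C9–C11 and brings C12 at the aldehyde oxidation level.

**Step 5**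
Reactants: 8 dienone acetal
Product: 9 9-(1,3-dioxolan-2-ylmethyl)-4,4,8,10β-tetramethyl-5αH-decal-2,8-dien-6α-ol
Conditions: Li (8 equiv), NH3(l)/THF, t-BuOH (3 equiv), −78 °C, 8 added to the metal solution; then NH4Cl
Reagents that add atoms: none
Why: dissolving-metal reduction of the ketone passes through a configurationally mobile carbinyl anion and should give the more stable equatorial 6α-alcohol (the axial 6β position is syn-diaxial to the 4β and 10β methyl groups, and hydride reagents attacking from the open α-face would give that unwanted epimer), while the isolated alkenes and the acetal are inert.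

**Step 6**
Reactants: 9 dienol acetal
Product: 10 9-(1,3-dioxolan-2-ylmethyl)-4,4,8,10β-tetramethyl-5αH-decal-8-en-6α-ol
Conditions: H2 (1 atm), Pd/C (10 wt %), EtOAc, rt
Reagents that add atoms: none
Why: catalytic hydrogenation saturates the cis-disubstituted 2,3-alkene of ring A, while the hindered tetrasubstituted 8,9-alkene is not reduced under these conditions; no stereocenter is formed.

**Step 7**
Reactants: 10 homoallylic alcohol
Product: 12 diol acetal 9β-(1,3-dioxolan-2-ylmethyl)-4,4,8β,10β-tetramethyl-5αH,9αH-decalin-6α,8α-diol, via C8 alkylborane 11 (not isolated)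
Conditions: BH3·THF (4 equiv), THF, 0 °C → rt; then 3 M NaOH, 30% H2O2, 0 °C → rt
Reagents that add atoms: hydrogen peroxide, OO
Why: hydroboration–oxidation, in which borane adds syn to the tetrasubstituted alkene from the α-face opposite the axial C10 methyl, with boron on the less hindered C8 and hydrogen on C9 next to the quaternary C10, and oxidation with retention sets the 8α-hydroxy (8β-methyl) and 9α-H (side chain β) centres together.

**Step 8**
Reactants: 12 diol acetal
Product: 14 6α,8α-bis(triethylsilyloxy)-13,14,15,16-tetranorlabdan-12-al, via N-(1-alkoxyalkyl)collidinium triflate 13 (not isolated)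
Conditions: TESOTf (5 equiv), 2,4,6-collidine (7 equiv), CH2Cl2, 0 °C; then H2O, rt
Reagents that add atoms: triethylsilyl trifluoromethanesulfonate, CC[Si](CC)(CC)OS(=O)(=O)C(F)(F)F; water, O
Why: the silyl triflate/pyridine-base acetal cleavage silylates both hydroxyl groups and turns the dioxolane into a collidinium salt that water hydrolyses to the aldehyde without acid, so the C12 aldehyde appears with the 8-hydroxyl already masked and can neither form a lactol nor suffer oxa-Michael addition in the next steps; no stereocenter is touched.

**Step 9**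
Reactants: 14 bis-silyl aldehyde
Product: 15 (12E)-6α,8α-bis(triethylsilyloxy)-15-norlabd-12-en-14-al
Conditions: Ph3P=C(CH3)CHO (2 equiv), toluene, 90 °C
Reagents that add atoms: 2-(triphenylphosphoranylidene)propanal, CC(C=O)=P(c1ccccc1)(c1ccccc1)c1ccccc1
Why: Wittig reaction with a stabilised ylide gives the α-methyl enal with C11 and the formyl group trans, which is the 12E geometry of the target.

**Step 10**
Reactants: 15 enal
Product: 16 6α,8α-bis(triethylsilyloxy)labda-12E,14-diene
Conditions: Ph3PCH3Br (3 equiv), KOt-Bu (2.8 equiv), THF, 0 °C → rt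
Reagents that add atoms: methyltriphenylphosphonium bromide, C[P+](c1ccccc1)(c1ccccc1)c1ccccc1.[Br-]
Why: Wittig methylenation of the enal completes the conjugated diene without touching the 12,13 geometry, the silyl ethers keeping the tertiary oxygen from adding to the enal under the basic conditions.

**Step 11**
Reactants: 16 bis-silyl diene
Product: 17 labda-12E,14-diene-6α,8α-diol
Conditions: Bu4NF (4 equiv), THF, rt → 50 °C
Reagents that add atoms: none
Why: fluoride-mediated desilylation removes both triethylsilyl ethers without acid, which spares the acid-sensitive pairing of tertiary 8-hydroxyl and 12,14-diene.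

**Step 12**
Reactants: 17 diene diol; 18 angelic acid
Product: 20 6α-angeloyloxylabda-12E,14-dien-8α-ol (the target), via angelic 2,4,6-trichlorobenzoic anhydride 19 (not isolated)
Conditions: 18 (3 equiv), 2,4,6-trichlorobenzoyl chloride (3 equiv), Et3N (6 equiv), toluene, rt; then 17, toluene, 80 °C
Reagents that add atoms: none
Why: Yamaguchi-type esterification through the mixed anhydride, run without a nucleophilic amine catalyst, acylates the secondary 6α-hydroxyl and leaves the tertiary 8-hydroxyl free, and it is the established way to make angelates without Z-to-E isomerisation to the tiglate.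

**Compound list**

1 | 2,6-dimethyl-1,4-benzoquinone | CC1=CC(=O)C=C(C)C1=O | starting material
2 | 4-methylpenta-1,3-diene | C=CC=C(C)C | starting material
3 | cis-fused adduct, (4aR,8aS)-2,5,5,8a-tetramethyl-4a,5,8,8a-tetrahydronaphthalene-1,4-dione | O=C1[C@@]2(C)CC=CC(C)(C)[C@H]2C(=O)C=C1C | intermediate
4 | trans-fused enedione, (4aS,8aS)-2,5,5,8a-tetramethyl-4a,5,8,8a-tetrahydronaphthalene-1,4-dione | O=C1[C@@]2(C)CC=CC(C)(C)[C@@H]2C(=O)C=C1C | intermediate
5 | lithium C9 enolate (2,8-diene, C6 ketone, O–Li on C9) | [Li]OC=1[C@@]2(C)CC=CC(C)(C)[C@@H]2C(=O)CC=1C | intermediate (not isolated)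
6 | C9 enol triflate, 4,4,8,10β-tetramethyl-6-oxo-5αH-decal-2,8-dien-9-yl trifluoromethanesulfonate | FC(F)(F)S(=O)(=O)OC=1[C@@]2(C)CC=CC(C)(C)[C@@H]2C(=O)CC=1C | intermediate
7 | (1,3-dioxolan-2-ylmethyl)zinc bromide | Br[Zn]CC1OCCO1 | starting material
8 | 9-(1,3-dioxolan-2-ylmethyl)-4,4,8,10β-tetramethyl-5αH-decal-2,8-dien-6-one | O1CCOC1CC=2[C@@]3(C)CC=CC(C)(C)[C@@H]3C(=O)CC=2C | intermediate
9 | 9-(1,3-dioxolan-2-ylmethyl)-4,4,8,10β-tetramethyl-5αH-decal-2,8-dien-6α-ol | O1CCOC1CC=2[C@@]3(C)CC=CC(C)(C)[C@@H]3[C@@H](O)CC=2C | intermediate
10 | 9-(1,3-dioxolan-2-ylmethyl)-4,4,8,10β-tetramethyl-5αH-decal-8-en-6α-ol | O1CCOC1CC=2[C@@]3(C)CCCC(C)(C)[C@@H]3[C@@H](O)CC=2C | intermediate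
11 | C8 alkylborane (8α-BH2, 9α-H, 6α-O-BH2) | O1CCOC1C[C@@H]2[C@@]3(C)CCCC(C)(C)[C@@H]3[C@@H](OB)C[C@@]2(C)B | intermediate (not isolated)
12 | diol acetal, 9β-(1,3-dioxolan-2-ylmethyl)-4,4,8β,10β-tetramethyl-5αH,9αH-decalin-6α,8α-diol | O1CCOC1C[C@@H]2[C@@]3(C)CCCC(C)(C)[C@@H]3[C@@H](O)C[C@@]2(C)O | intermediate
13 | N-(1-alkoxyalkyl)collidinium triflate (C12 bears the 2,4,6-trimethylpyridinium nitrogen and OCH2CH2OSiEt3; both ring oxygens silylated; C12 epimer mixture) | CC[Si](CC)(CC)OCCOC(C[C@@H]1[C@@]2(C)CCCC(C)(C)[C@@H]2[C@@H](O[Si](CC)(CC)CC)C[C@@]1(C)O[Si](CC)(CC)CC)[n+]1c(C)cc(C)cc1C.[O-]S(=O)(=O)C(F)(F)F | intermediate (not isolated)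
14 | 6α,8α-bis(triethylsilyloxy)-13,14,15,16-tetranorlabdan-12-al | O=CC[C@@H]1[C@@]2(C)CCCC(C)(C)[C@@H]2[C@@H](O[Si](CC)(CC)CC)C[C@@]1(C)O[Si](CC)(CC)CC | intermediate
15 | (12E)-6α,8α-bis(triethylsilyloxy)-15-norlabd-12-en-14-al | O=C/C(C)=C/C[C@@H]1[C@@]2(C)CCCC(C)(C)[C@@H]2[C@@H](O[Si](CC)(CC)CC)C[C@@]1(C)O[Si](CC)(CC)CC | intermediate
16 | 6α,8α-bis(triethylsilyloxy)labda-12E,14-diene | C=C/C(C)=C/C[C@@H]1[C@@]2(C)CCCC(C)(C)[C@@H]2[C@@H](O[Si](CC)(CC)CC)C[C@@]1(C)O[Si](CC)(CC)CC | intermediate
17 | labda-12E,14-diene-6α,8α-diol | C=C/C(C)=C/C[C@@H]1[C@@]2(C)CCCC(C)(C)[C@@H]2[C@@H](O)C[C@@]1(C)O | intermediate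
18 | angelic acid, (Z)-2-methylbut-2-enoic acid | C/C=C(/C)C(=O)O | starting material
19 | angelic 2,4,6-trichlorobenzoic anhydride | C/C=C(/C)C(=O)OC(=O)c1c(Cl)cc(Cl)cc1Cl | intermediate (not isolated)
20 | 6α-angeloyloxylabda-12E,14-dien-8α-ol (CNP0582767.1) | C=C/C(C)=C/C[C@@H]1[C@@]2(C)CCCC(C)(C)[C@@H]2[C@@H](OC(=O)/C(C)=C\C)C[C@@]1(C)O | target

**Count and risks**

Total step count: 12. Longest linear sequence: 12 steps (1 and 2 to 20); 7 and 18 are bought.

Step 1 (the labelled step). What may go wrong: after the first C1–C10 bond the ion pair loses a proton or closes through oxygen instead of forming C4–C5; the diene oligomerises under the strong acid; or the catalyst distinguishes the two quinone faces poorly. Fallback, with known chemistry, setting out from 1 and 2 and returning at 4: catalyst control is given up. Compounds 1 and 2 are combined without promoter under high pressure (about 12 kbar, CH2Cl2, rt), the established remedy for Diels–Alder reactions of dienes with a cis substituent on the terminus. This should give the cis adduct as a racemate, that is 3 together with its mirror image, the ent-cis adduct F1. DBU as in step 2 should turn this into 4 together with the ent-trans-enedione F2. Preparative chromatography on a chiral stationary phase (amylose tris(3,5-dimethylphenylcarbamate), CO2/MeOH) then separates 4 from F2.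

Step 7. What may go wrong: slow or incomplete addition of borane to the hindered tetrasubstituted alkene, boron ending on C9 instead of C8, or migration of the tertiary borane on warming. Fallback, setting out from 10 and returning at 12: oxygen and hydrogen are delivered separately. mCPBA (NaHCO3, CH2Cl2, 0 °C) should epoxidise the 8,9-alkene on the open α-face to give the 8α,9α-epoxide F3. Cp2TiCl (trivalent titanium, made from Cp2TiCl2 and Mn dust) in THF with 1,4-cyclohexadiene then opens the oxirane homolytically. The titanium alkoxide should stay on the less congested C8, and the tertiary C9 radical should take a hydrogen atom on the α-face, which gives 12 after aqueous work-up.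

Step 3. What may go wrong: 1,2-attack of the hydride on the C6 carbonyl, or proton transfer that moves the enolate to the C6 side before sulfonylation, so that regiocontrol is lost. Fallback, setting out from 4 and returning at 6: reduction and sulfonylation are separated. Copper hydride catalysis ([(Ph3P)CuH]6 (3 mol %), PhMe2SiH, toluene, rt), which adds only in conjugate fashion, should give the isolable C9 dimethylphenylsilyl enol ether F4. CsF and PhNTf2 in DME then convert it into 6.

**Further compounds**

F1 | step 1 | ent-cis adduct, (4aS,8aR)-2,5,5,8a-tetramethyl-4a,5,8,8a-tetrahydronaphthalene-1,4-dione | O=C1[C@]2(C)CC=CC(C)(C)[C@@H]2C(=O)C=C1C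
F2 | step 1 | ent-trans-enedione, (4aR,8aR)-2,5,5,8a-tetramethyl-4a,5,8,8a-tetrahydronaphthalene-1,4-dione | O=C1[C@]2(C)CC=CC(C)(C)[C@H]2C(=O)C=C1C
F3 | step 7 | 8α,9α-epoxide, 9β-(1,3-dioxolan-2-ylmethyl)-8α,9α-epoxy-4,4,8β,10β-tetramethyl-5αH-decalin-6α-ol | O1CCOC1C[C@]2(O3)[C@@]4(C)CCCC(C)(C)[C@@H]4[C@@H](O)C[C@]23C
F4 | step 3 | C9 dimethylphenylsilyl enol ether (2,8-diene, C6 ketone) | C[Si](C)(c1ccccc1)OC=1[C@@]2(C)CC=CC(C)(C)[C@@H]2C(=O)CC=1C
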